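**Retrosynthetic overview**
- Both C–Br bonds come from alcohols by Appel inversion (allylic C13 last, ring C9 earlier); the Z-enyne comes from cross-metathesis of a terminal alkene with a silyl enyne.
- The C11=C12 Z-alkene comes from semihydrogenation of an alkyne.
- The only ring, the tetrahydrofuran, is formed once: 5-endo opening of a (9S,10S)-alkynyl epoxide by the C7 hydroxyl with inversion at C10; the epoxide comes from Shi epoxidation of an E-enyne.
- The E-enyne comes from Sonogashira coupling of an E-vinyl iodide with the TBS ether of (S)-pent-1-yn-3-ol (source of C13).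
- The vinyl iodide comes from an anti-chlorohydrin made by propargylation of (R)-2-chloropent-4-enal (C6 by organocatalytic chlorination, C7 by Cornforth-type addition).

Assumption: (S)-pent-1-yn-3-ol is bought as the single enantiomer, and L-prolinamide/NCS is taken to give the (2R)-chloroaldehyde (D-prolinamide is used if the first run shows the opposite sense).

Atom numbers C1–C15 in the "Why" lines follow the target chain (C1 alkyne terminus, C15 methyl).

Step 1
Reactants: 1 pent-4-enal; 2 N-chlorosuccinimide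
Product: 3 (2R)-2-chloropent-4-enal
Conditions: NCS, L-prolinamide (10 mol %), CH2Cl2, 0 °C to rt; silica plug, used at once
Reagents that add atoms: N-chlorosuccinimide, ClN1C(=O)CCC1=O
Why: Enamine-mediated organocatalytic α-chlorination, in which the amide N–H delivers chlorine to one enamine face and sets C6 (R).

Step 2
Reactants: 3 (2R)-2-chloropent-4-enal; 4 allenylboronic acid pinacol ester
Product: 6 (4S,5R)-5-chlorooct-7-en-1-yn-4-ol, via pinacol borate ester 5 (not isolated)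
Conditions: (S)-TRIP [(S)-3,3′-bis(2,4,6-triisopropylphenyl)-1,1′-binaphthyl-2,2′-diyl hydrogen phosphate] (5 mol %), 4 Å MS, toluene, −30 °C; pH 7 buffer work-up
Reagents that add atoms: allenylboronic acid pinacol ester, C=C=CB1OC(C)(C)C(C)(C)O1
Why: Brønsted-acid-catalysed allenylboration (propargylation) through a cyclic transition state, in which Cornforth attack anti to the C–Cl dipole and the acid antipode (chosen to favour the same Si face) set C7 (S) as the anti-chlorohydrin.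

Step 3
Reactants: 6 (4S,5R)-5-chlorooct-7-en-1-yn-4-ol; 7 tributyltin hydride; 8 iodine
Product: 10 (1E,4S,5R)-5-chloro-1-iodoocta-1,7-dien-4-ol, via E-vinylstannane 9 (not isolated)
Conditions: Bu3SnH, Pd2(dba)3 (1 mol %), Cy3P·HBF4 (4 mol %), i-Pr2NEt (8 mol %), CH2Cl2, 0 °C; then I2, 0 °C
Reagents that add atoms: iodine, II
Why: Pd-catalysed syn-hydrostannation puts tin on the terminal carbon (bulky phosphine) and iododestannylation proceeds with retention to give the E-vinyl iodide, leaving the alkene, chloride and free hydroxyl untouched.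

Step 4
Reactants: 11 (3S)-pent-1-yn-3-ol; 12 tert-butyldimethylsilyl chloride
Product: 13 (3S)-3-[(tert-butyldimethylsilyl)oxy]pent-1-yne
Conditions: TBSCl, imidazole, DMF, 0 °C to rt
Reagents that add atoms: tert-butyldimethylsilyl chloride, CC(C)(C)[Si](C)(C)Cl
Why: Standard silyl ether formation that masks the propargylic hydroxyl (future C13) without touching its configuration.

Step 5
Reactants: 10 (1E,4S,5R)-5-chloro-1-iodoocta-1,7-dien-4-ol; 13 (3S)-3-[(tert-butyldimethylsilyl)oxy]pent-1-yne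
Product: 14 (4R,5S,7E,11S)-11-[(tert-butyldimethylsilyl)oxy]-4-chlorotrideca-1,7-dien-9-yn-5-ol
Conditions: Pd(PPh3)2Cl2 (3 mol %), CuI (6 mol %), Et3N, THF, rt, degassed
Reagents that add atoms: (3S)-3-[(tert-butyldimethylsilyl)oxy]pent-1-yne, C#C[C@@H](O[Si](C)(C)C(C)(C)C)CC
Why: Sonogashira coupling joins C10 to C11 with retention of the E geometry and is mild enough for the chlorohydrin.

Step 6
Reactants: 14 (4R,5S,7E,11S)-11-[(tert-butyldimethylsilyl)oxy]-4-chlorotrideca-1,7-dien-9-yn-5-ol; 15 potassium peroxymonosulfate (Oxone)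
Product: 16 (2S,3R)-3-chloro-1-{(2S,3S)-3-[(3S)-3-[(tert-butyldimethylsilyl)oxy]pent-1-yn-1-yl]oxiran-2-yl}hex-5-en-2-ol
Conditions: ent-Shi ketone (1,2:4,5-di-O-isopropylidene-β-L-erythro-2,3-hexodiulo-2,6-pyranose, 3 equiv), Oxone (2KHSO5·KHSO4·K2SO4), NaHCO3, Bu4NHSO4 (cat.), MeCN/aq. Na2EDTA, 0 °C, pH 7–8
Reagents that add atoms: potassium peroxymonosulfate, [K+].[O-]S(=O)(=O)OO
Why: Shi asymmetric epoxidation by the chiral dioxirane (spiro transition state) attacks only the E-alkene of the enyne and sets C9 (S) and C10 (S) under catalyst control, while the near-neutral pH keeps the chlorohydrin from closing to an epoxide.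

Step 7
Reactants: 16 (2S,3R)-3-chloro-1-{(2S,3S)-3-[(3S)-3-[(tert-butyldimethylsilyl)oxy]pent-1-yn-1-yl]oxiran-2-yl}hex-5-en-2-ol
Product: 17 (2R,3S,5S)-2-[(3S)-3-[(tert-butyldimethylsilyl)oxy]pent-1-yn-1-yl]-5-[(1R)-1-chlorobut-3-en-1-yl]oxolan-3-ol
Conditions: BF3·OEt2 (0.2 equiv), CH2Cl2, −78 to −30 °C
Reagents that add atoms: none
Why: Acid-promoted 5-endo epoxide opening by the C7 hydroxyl at the alkyne-activated propargylic carbon goes with inversion at C10 (now R) and gives the 2,5-trans tetrahydrofuran with the C9 hydroxyl trans to the alkynyl group.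

Step 8
Reactants: 17 (2R,3S,5S)-2-[(3S)-3-[(tert-butyldimethylsilyl)oxy]pent-1-yn-1-yl]-5-[(1R)-1-chlorobut-3-en-1-yl]oxolan-3-ol; 18 carbon tetrabromide
Product: 19 (2R,3R,5S)-3-bromo-2-[(3S)-3-[(tert-butyldimethylsilyl)oxy]pent-1-yn-1-yl]-5-[(1R)-1-chlorobut-3-en-1-yl]oxolane
Conditions: CBr4, (n-Oct)3P, toluene, 70 °C
Reagents that add atoms: carbon tetrabromide, BrC(Br)(Br)Br
Why: Appel bromination, in which bromide displaces the oxyphosphonium by SN2 with inversion and sets C9 (R) cis to the small, linear alkynyl group.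

Step 9
Reactants: 19 (2R,3R,5S)-3-bromo-2-[(3S)-3-[(tert-butyldimethylsilyl)oxy]pent-1-yn-1-yl]-5-[(1R)-1-chlorobut-3-en-1-yl]oxolane; 20 dihydrogen
Product: 21 (2R,3R,5S)-3-bromo-2-[(1Z,3S)-3-[(tert-butyldimethylsilyl)oxy]pent-1-en-1-yl]-5-[(1R)-1-chlorobut-3-en-1-yl]oxolane
Conditions: H2 (1 atm), Pd/CaCO3 poisoned with Pb(OAc)2, EtOAc/pyridine/1-octene 10:1:1, rt, stopped at full alkyne conversion
Reagents that add atoms: none
Why: Lindlar syn-semihydrogenation gives the C11=C12 Z-alkene, with the poisoned catalyst and sacrificial 1-octene sparing the terminal alkene and both carbon–halogen bonds.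

Step 10
Reactants: 22 vinyl bromide; 23 (triisopropylsilyl)acetylene
Product: 24 triisopropyl(but-3-en-1-yn-1-yl)silane
Conditions: Pd(PPh3)2Cl2 (2 mol %), CuI (4 mol %), i-Pr2NH, THF, 0 °C to rt
Reagents that add atoms: vinyl bromide, C=CBr
Why: Sonogashira coupling gives the silyl-capped conjugated enyne used as the metathesis partner.

Step 11
Reactants: 21 (2R,3R,5S)-3-bromo-2-[(1Z,3S)-3-[(tert-butyldimethylsilyl)oxy]pent-1-en-1-yl]-5-[(1R)-1-chlorobut-3-en-1-yl]oxolane; 24 triisopropyl(but-3-en-1-yn-1-yl)silane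
Product: 25 (2R,3R,5S)-3-bromo-2-[(1Z,3S)-3-[(tert-butyldimethylsilyl)oxy]pent-1-en-1-yl]-5-[(1R,3Z)-1-chloro-6-(triisopropylsilyl)hex-3-en-5-yn-1-yl]oxolane
Conditions: 24 (4 equiv), second-generation Grubbs catalyst RuCl2(=CHPh)(PCy3)(H2IMes) (10 mol %), benzene, 60 °C; Z isomer separated on AgNO3-impregnated silica
Reagents that add atoms: triisopropyl(but-3-en-1-yn-1-yl)silane, C=CC#C[Si](C(C)C)(C(C)C)C(C)C
Why: Alkene cross-metathesis with a conjugated enyne runs through an alkynyl-substituted ruthenium alkylidene that favours the Z-enyne (expected about 5:1 or better), while the internal Z-alkene flanked by two branched carbons is too hindered to take part.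

Step 12
Reactants: 25 (2R,3R,5S)-3-bromo-2-[(1Z,3S)-3-[(tert-butyldimethylsilyl)oxy]pent-1-en-1-yl]-5-[(1R,3Z)-1-chloro-6-(triisopropylsilyl)hex-3-en-5-yn-1-yl]oxolane
Product: 26 (1Z,3S)-1-[(2R,3R,5S)-3-bromo-5-[(1R,3Z)-1-chlorohex-3-en-5-yn-1-yl]oxolan-2-yl]pent-1-en-3-ol
Conditions: Bu4NF (4 equiv), AcOH (4 equiv), THF, 0 °C to rt
Reagents that add atoms: none
Why: Fluoride-mediated desilylation removes the alkynyl TIPS group and the TBS ether together, and the acetic acid buffer suppresses E2 loss of HBr across C9–C10.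

Step 13
Reactants: 26 (1Z,3S)-1-[(2R,3R,5S)-3-bromo-5-[(1R,3Z)-1-chlorohex-3-en-5-yn-1-yl]oxolan-2-yl]pent-1-en-3-ol; 18 carbon tetrabromide
Product: 27 (2R,3R,5S)-3-bromo-2-[(1Z,3R)-3-bromopent-1-en-1-yl]-5-[(1R,3Z)-1-chlorohex-3-en-5-yn-1-yl]oxolane, that is (3Z,6R,7S,9R,10R,11Z,13R)-9,13-dibromo-6-chloro-7,10-epoxypentadeca-3,11-dien-1-yne
Conditions: CBr4 (1.5 equiv), PPh3 (1.6 equiv), CH2Cl2, −20 to 0 °C, 30 min
Reagents that add atoms: carbon tetrabromide, BrC(Br)(Br)Br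
Why: Appel reaction with SN2 inversion at C13 (S to R), where the SN2′ path is disfavoured because C11 is flanked by the oxygen-bearing C10, and the short cold reaction limits bromide exchange.

**Compound list**
1 | pent-4-enal | C=CCCC=O | starting material
2 | N-chlorosuccinimide | ClN1C(=O)CCC1=O | starting material
3 | (2R)-2-chloropent-4-enal | C=CC[C@@H](Cl)C=O | intermediate
4 | allenylboronic acid pinacol ester (4,4,5,5-tetramethyl-2-(propa-1,2-dien-1-yl)-1,3,2-dioxaborolane) | C=C=CB1OC(C)(C)C(C)(C)O1 | starting material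
5 | 2-{[(4S,5R)-5-chlorooct-7-en-1-yn-4-yl]oxy}-4,4,5,5-tetramethyl-1,3,2-dioxaborolane (pinacol borate ester, formed in the flask) | C=CC[C@@H](Cl)[C@@H](OB1OC(C)(C)C(C)(C)O1)CC#C | intermediate
6 | (4S,5R)-5-chlorooct-7-en-1-yn-4-ol | C=CC[C@@H](Cl)[C@@H](O)CC#C | intermediate
7 | tributyltin hydride | CCCC[SnH](CCCC)CCCC | starting material
8 | iodine | II | starting material
9 | (1E,4S,5R)-5-chloro-1-(tributylstannyl)octa-1,7-dien-4-ol (E-vinylstannane, formed in the flask) | C=CC[C@@H](Cl)[C@@H](O)C/C=C/[Sn](CCCC)(CCCC)CCCC | intermediate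
10 | (1E,4S,5R)-5-chloro-1-iodoocta-1,7-dien-4-ol | C=CC[C@@H](Cl)[C@@H](O)C/C=C/I | intermediate
11 | (3S)-pent-1-yn-3-ol | C#C[C@@H](O)CC | starting material
12 | tert-butyldimethylsilyl chloride | CC(C)(C)[Si](C)(C)Cl | starting material
13 | (3S)-3-[(tert-butyldimethylsilyl)oxy]pent-1-yne | C#C[C@@H](O[Si](C)(C)C(C)(C)C)CC | intermediate
14 | (4R,5S,7E,11S)-11-[(tert-butyldimethylsilyl)oxy]-4-chlorotrideca-1,7-dien-9-yn-5-ol | C=CC[C@@H](Cl)[C@@H](O)C/C=C/C#C[C@@H](O[Si](C)(C)C(C)(C)C)CC | intermediate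
15 | potassium peroxymonosulfate (KHSO5, the oxidant of Oxone) | [K+].[O-]S(=O)(=O)OO | starting material
16 | (2S,3R)-3-chloro-1-{(2S,3S)-3-[(3S)-3-[(tert-butyldimethylsilyl)oxy]pent-1-yn-1-yl]oxiran-2-yl}hex-5-en-2-ol | C=CC[C@@H](Cl)[C@@H](O)C[C@@H]1O[C@H]1C#C[C@@H](O[Si](C)(C)C(C)(C)C)CC | intermediate
17 | (2R,3S,5S)-2-[(3S)-3-[(tert-butyldimethylsilyl)oxy]pent-1-yn-1-yl]-5-[(1R)-1-chlorobut-3-en-1-yl]oxolan-3-ol | C=CC[C@@H](Cl)[C@@H]1C[C@H](O)[C@@H](C#C[C@@H](O[Si](C)(C)C(C)(C)C)CC)O1 | intermediate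
18 | carbon tetrabromide | BrC(Br)(Br)Br | starting material
19 | (2R,3R,5S)-3-bromo-2-[(3S)-3-[(tert-butyldimethylsilyl)oxy]pent-1-yn-1-yl]-5-[(1R)-1-chlorobut-3-en-1-yl]oxolane | C=CC[C@@H](Cl)[C@@H]1C[C@@H](Br)[C@@H](C#C[C@@H](O[Si](C)(C)C(C)(C)C)CC)O1 | intermediate
20 | dihydrogen | [H][H] | starting material
21 | (2R,3R,5S)-3-bromo-2-[(1Z,3S)-3-[(tert-butyldimethylsilyl)oxy]pent-1-en-1-yl]-5-[(1R)-1-chlorobut-3-en-1-yl]oxolane | C=CC[C@@H](Cl)[C@@H]1C[C@@H](Br)[C@@H](/C=C\[C@@H](O[Si](C)(C)C(C)(C)C)CC)O1 | intermediate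
22 | vinyl bromide | C=CBr | starting material
23 | (triisopropylsilyl)acetylene | C#C[Si](C(C)C)(C(C)C)C(C)C | starting material
24 | triisopropyl(but-3-en-1-yn-1-yl)silane | C=CC#C[Si](C(C)C)(C(C)C)C(C)C | intermediate
25 | (2R,3R,5S)-3-bromo-2-[(1Z,3S)-3-[(tert-butyldimethylsilyl)oxy]pent-1-en-1-yl]-5-[(1R,3Z)-1-chloro-6-(triisopropylsilyl)hex-3-en-5-yn-1-yl]oxolane | CC(C)[Si](C(C)C)(C(C)C)C#C/C=C\C[C@@H](Cl)[C@@H]1C[C@@H](Br)[C@@H](/C=C\[C@@H](O[Si](C)(C)C(C)(C)C)CC)O1 | intermediate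
26 | (1Z,3S)-1-[(2R,3R,5S)-3-bromo-5-[(1R,3Z)-1-chlorohex-3-en-5-yn-1-yl]oxolan-2-yl]pent-1-en-3-ol | C#C/C=C\C[C@@H](Cl)[C@@H]1C[C@@H](Br)[C@@H](/C=C\[C@@H](O)CC)O1 | intermediate
27 | (2R,3R,5S)-3-bromo-2-[(1Z,3R)-3-bromopent-1-en-1-yl]-5-[(1R,3Z)-1-chlorohex-3-en-5-yn-1-yl]oxolane | C#C/C=C\C[C@@H](Cl)[C@@H]1C[C@@H](Br)[C@@H](/C=C\[C@H](Br)CC)O1 | target

**Step count and risks**
Total steps: 13. Longest linear sequence: 11 (steps 1, 2, 3, 5, 6, 7, 8, 9, 11, 12, 13).

First risk, step 2. The α-chloroaldehyde is configurationally labile and the anti selectivity of a boron propargylation on it is not guaranteed. The fallback sets out from 3 and uses a lithium enolate aldol, the best-behaved addition to α-chloroaldehydes. The lithium enolate of N-methoxy-N-methylacetamide (LiN(i-Pr)2, THF, −78 °C, cold quench) adds to 3 to give the anti aldol (3S,4R)-4-chloro-3-hydroxy-N-methoxy-N-methylhept-6-enamide F1. Reduction with i-Bu2AlH at −78 °C gives (3S,4R)-4-chloro-3-hydroxyhept-6-enal F2. Takai iodo-olefination (CHI3, CrCl2, THF, 0 °C) then gives the E-vinyl iodide directly, so the fallback comes back to the route at 10 and bypasses steps 2 and 3.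

Second risk, step 11. The Z:E ratio of the enyne cross-metathesis may be poor, or the catalyst may stall on this halogenated substrate. The fallback sets out from 21 and builds the Z-enyne by olefination instead. Selective dihydroxylation of the terminal alkene (OsO4 cat., NMO, acetone/H2O; the hindered, electron-poor internal Z-alkene reacts far more slowly) gives (4R)-4-[(2S,4R,5R)-4-bromo-5-[(1Z,3S)-3-[(tert-butyldimethylsilyl)oxy]pent-1-en-1-yl]oxolan-2-yl]-4-chlorobutane-1,2-diol F3. Cleavage with NaIO4 gives (3R)-3-[(2S,4R,5R)-4-bromo-5-[(1Z,3S)-3-[(tert-butyldimethylsilyl)oxy]pent-1-en-1-yl]oxolan-2-yl]-3-chloropropanal F4. Peterson olefination with lithiated 1,3-bis(triisopropylsilyl)propyne (n-BuLi, THF, −78 °C to rt) passes through the β-silyl alkoxide of (1R)-1-[(2S,4R,5R)-4-bromo-5-[(1Z,3S)-3-[(tert-butyldimethylsilyl)oxy]pent-1-en-1-yl]oxolan-2-yl]-1-chloro-4,6-bis(triisopropylsilyl)hex-5-yn-3-ol F5, whose syn elimination gives the Z-enyne. The fallback comes back to the route at 25.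

Third risk, step 13. The secondary Z-allylic alcohol can give SN2′ product, E/Z scrambling or partial loss of configuration under phosphonium activation. The fallback sets out from 26 and separates activation from displacement. Mesylation at −40 °C (MsCl, Et3N, CH2Cl2) gives (1Z,3S)-1-[(2R,3R,5S)-3-bromo-5-[(1R,3Z)-1-chlorohex-3-en-5-yn-1-yl]oxolan-2-yl]pent-1-en-3-yl methanesulfonate F6. This is treated cold (−40 to −10 °C) with LiBr in THF for a discrete SN2 displacement with inversion. The fallback comes back to the route at 27.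

**Further compounds**
F1 | step 2 | (3S,4R)-4-chloro-3-hydroxy-N-methoxy-N-methylhept-6-enamide | C=CC[C@@H](Cl)[C@@H](O)CC(=O)N(C)OC
F2 | step 2 | (3S,4R)-4-chloro-3-hydroxyhept-6-enal | C=CC[C@@H](Cl)[C@@H](O)CC=O
F3 | step 11 | (4R)-4-[(2S,4R,5R)-4-bromo-5-[(1Z,3S)-3-[(tert-butyldimethylsilyl)oxy]pent-1-en-1-yl]oxolan-2-yl]-4-chlorobutane-1,2-diol | OCC(O)C[C@@H](Cl)[C@@H]1C[C@@H](Br)[C@@H](/C=C\[C@@H](O[Si](C)(C)C(C)(C)C)CC)O1
F4 | step 11 | (3R)-3-[(2S,4R,5R)-4-bromo-5-[(1Z,3S)-3-[(tert-butyldimethylsilyl)oxy]pent-1-en-1-yl]oxolan-2-yl]-3-chloropropanal | O=CC[C@@H](Cl)[C@@H]1C[C@@H](Br)[C@@H](/C=C\[C@@H](O[Si](C)(C)C(C)(C)C)CC)O1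
F5 | step 11 | (1R)-1-[(2S,4R,5R)-4-bromo-5-[(1Z,3S)-3-[(tert-butyldimethylsilyl)oxy]pent-1-en-1-yl]oxolan-2-yl]-1-chloro-4,6-bis(triisopropylsilyl)hex-5-yn-3-ol | CC(C)[Si](C(C)C)(C(C)C)C#CC(C(O)C[C@@H](Cl)[C@@H]1C[C@@H](Br)[C@@H](/C=C\[C@@H](O[Si](C)(C)C(C)(C)C)CC)O1)[Si](C(C)C)(C(C)C)C(C)C
F6 | step 13 | (1Z,3S)-1-[(2R,3R,5S)-3-bromo-5-[(1R,3Z)-1-chlorohex-3-en-5-yn-1-yl]oxolan-2-yl]pent-1-en-3-yl methanesulfonate | C#C/C=C\C[C@@H](Cl)[C@@H]1C[C@@H](Br)[C@@H](/C=C\[C@@H](OS(C)(=O)=O)CC)O1
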